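Raise the temperature from 0 °C to 6 °C and E levels off at 38.6% instead of 42.7%. The steps proposed show where to look. X turns into Q, and Q then either meets G and gives E, at a rate that goes with Q, or meets a second Q and gives J, at a rate that goes with Q squared. So with G held, the lower Q stands, the larger the share of Q that reaches E (the selectivity). Q isn't read, so carry something you can read: Tuesday's flask gives 0.427 for the yield on X, the E made per X charged.

| flask | Z | X | temperature | remark | time |
|---|---|---|---|---|---|
| Tuesday's | 0.20 M | 0.20 M | 0 °C | the very flask that is asked about, followed so far |  |
| Friday's | 0.20 M | 0.20 M | 6 °C | run made earlier |  |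
| flask | 0.20 M | 0.200 M | 0 °C |  | 6.0 h |

- Tuesday's (time / min: E / %): 15.0: 34.7; 40.0: 42.2; 80.0: 42.8; 120: 42.7; 180: 42.9; 240: 42.5
- Friday's (time / min: E / %): 15.0: 37.9; 40.0: 38.9; 80.0: 38.7; 120: 38.7; 180: 38.3; 240: 38.3

(readings scatter by 0.3 percentage points)

- theta: change nothing and wait 3.0 h more
- epsilon: at 6.0 h raise the temperature by 15 K, then wait 3.0 h
- zeta: at 6.0 h add Z, 50.0% of the amount charged, then wait 3.0 h
- beta: at 6.0 h add X, 50.0% of the amount charged, then wait 3.0 h

- E is meant together with its D
- solid, in amounts per volume of the solution: D
- what is added takes up no volume worth counting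
- what was read earlier has a scatter of 0.3 percentage points, one standard deviation
- steps that have been proposed: Z <-> G; X -> Q; G + Q -> E; 2 Q -> J; D <-> E

* E, in percent of the Z first charged, at 6.0 h
* the option that brings most further E ("none" if no option brings more than 2 percentage points) (theta / epsilon / zeta / beta / none)
* E present, in percent of the Z first charged, after zeta
* E present, in percent of the Z first charged, after beta

Take the times from short to long in Tuesday's flask, the one asked about. First comes the rise of E: if the gap to the plateau closes by steady halving, it halves in about 6.22 min, as read from the first reading. From 80.0 min to 240 min the readings stay within 0.4 percentage points of each other, at a scatter of 0.3 points. Then comes your wait, 57.9 of those half-times, so I expect E at 42.7% at 6.0 h, because the half-time is far shorter than the wait.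

Since 57.3% of the Z charged has not become E and no proposed step takes away E counted together with its D, I take X as the limiting reagent. Waiting, heating and zeta bring no new X, so I expect no gain from them. Beta brings 0.100 M of X to 0.115 M of charged Z not turned into E, a ratio of 0.870 against 1.00 at the start. As my estimate I keep the yield on X, which gives 21 points more and 64.1% in all.

The forecast gives 42.7% at 6.0 h (range 42.4% to 43%), 42.7% after zeta and 62.5% after beta (range 58.5% to 66%), and names beta as best. Of the other options it says: “Waiting, heating or adding Z gives nothing, because no Q remains.” Its beta figure stands below my 64.1%, though mine lies inside its range.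

The flask gives 42.5% at 6.0 h and 42.5% after zeta, while beta, the best option, brings 30 points and reaches 72.8%. At 360 min in the flask, 0% of the X charged was left and 40.2% of the Z was free. The portion of X added in beta, half the first charge, gave a yield on X of 0.604, more than the 0.427 read for the first charge.

    Z ⇌ G (K = 0.430, k = 0.0490 min⁻¹, Ea = 85.0 kJ mol⁻¹, ΔH = −67.0 kJ mol⁻¹)
    X → Q (k = 0.180 min⁻¹, Ea = 86.0 kJ mol⁻¹)
    G + Q → E (k = 42.0 M⁻¹ min⁻¹, Ea = 53.0 kJ mol⁻¹)
    2 Q → J (k = 29.0 M⁻¹ min⁻¹, Ea = 48.0 kJ mol⁻¹)
    D ⇌ E, rate k5*(cs5 - [E]) while solid is left; crystals form when [E] > cs5 (solubility = 9.30 mM, k = 13.0 min⁻¹)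
    (constants at 0 °C)

Now take the neighbour flask with 0.050 M of X. The carried yield of 0.427 gives 10.7% of the Z charged. That neighbour flask gives 19.1%, a yield on X of 0.764, again more E per X than the 0.427 read in Tuesday's flask.

Readings and results are calculated from invented constants; noise was put on by code.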